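**Retrosynthetic overview**
1. The target comes from its tetra-O-benzyl ether by neutral hydrogenolysis; that ketone comes from the cis-(3S,4S)-isoflavan-4-ol by oxidation at C4.
2. C3 (with a temporary C4 centre) is set on the flat epoxy-isoflavone in one reductase-like transfer-hydrogenation cascade with dynamic kinetic resolution.
3. The oxirane is the second ring formed, by asymmetric epoxidation of the prenyl alkene (epoxidase logic). The prenyl group comes from an aryl bromide by Stille coupling, placed after the one step an electron-rich alkene would not survive.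
4. The pyranone C ring is the first ring formed: a one-flask oxidative Cβ→Cα aryl shift and O1–C2 closure on the free 2′-hydroxychalcone (isoflavone-synthase logic), not a deoxybenzoin or an aryl–C3 coupling.
5. The chalcone comes from benzylated phloroacetophenone and benzylated 5-bromoprotocatechualdehyde; the A and B rings are bought.

Assumption: the SMILES is read as the (3S)-isoflavanone carrying a (2R)-oxirane; benzyl bromide, tributyl(prenyl)stannane, the D-fructose-derived Shi ketone and the Ru–TsDPEN catalyst are bought.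

**Step 1**
Reactants: 1 phloroacetophenone (1-(2,4,6-trihydroxyphenyl)ethan-1-one)
Product: 2 dibenzyl ketone (1-[2,4-bis(benzyloxy)-6-hydroxyphenyl]ethan-1-one)
Conditions: BnBr (2.1 equiv), K2CO3 (2.2 equiv), DMF, 0 °C to rt
Reagents that add atoms: benzyl bromide, BrCc1ccccc1
Why: Williamson ether synthesis in which the para hydroxyl and one ortho hydroxyl are alkylated while the last ortho hydroxyl, held in a hydrogen bond to the acetyl carbonyl, stays free.

**Step 2**
Reactants: 3 bromocatechol aldehyde (3-bromo-4,5-dihydroxybenzaldehyde)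
Product: 4 dibenzyl bromoaldehyde (3,4-bis(benzyloxy)-5-bromobenzaldehyde)
Conditions: BnBr (2.4 equiv), K2CO3 (2.5 equiv), DMF, 60 °C
Reagents that add atoms: benzyl bromide, BrCc1ccccc1
Why: Williamson ether synthesis of both catechol hydroxyls, with the aldehyde and the aryl bromide inert to carbonate.

**Step 3**
Reactants: 2 dibenzyl ketone (1-[2,4-bis(benzyloxy)-6-hydroxyphenyl]ethan-1-one); 4 dibenzyl bromoaldehyde (3,4-bis(benzyloxy)-5-bromobenzaldehyde)
Product: 5 chalcone ((E)-1-[2,4-bis(benzyloxy)-6-hydroxyphenyl]-3-[3,4-bis(benzyloxy)-5-bromophenyl]prop-2-en-1-one)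
Conditions: KOH (50% aq.), EtOH–THF, rt
Reagents that add atoms: none
Why: Claisen–Schmidt aldol condensation of the methyl ketone enolate with the non-enolisable aldehyde, followed by E1cB dehydration to the thermodynamically favoured (E)-enone.

**Step 4**
Reactants: 5 chalcone ((E)-1-[2,4-bis(benzyloxy)-6-hydroxyphenyl]-3-[3,4-bis(benzyloxy)-5-bromophenyl]prop-2-en-1-one)
Product: 7 bromoisoflavone (5,7-bis(benzyloxy)-3-[3,4-bis(benzyloxy)-5-bromophenyl]-4H-chromen-4-one), via keto acetal 6 (not isolated)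
Conditions: Tl(NO3)3·3H2O (1.2 equiv), MeOH–HC(OMe)3, rt; then 10% HCl, MeOH–THF, 60 °C
Reagents that add atoms: none
Why: Thallium(III)-mediated oxidative rearrangement of a 2′-hydroxy-6′-alkoxychalcone, in which methoxythallation at Cβ triggers a 1,2-shift of the electron-rich para-benzyloxyaryl ring to Cα to give the dimethyl acetal, and acid then lets the free phenol attack the acetal carbon and expel both methanols taken up from the solvent to close the pyranone ring (no stereocentre is retained).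

**Step 5**
Reactants: 7 bromoisoflavone (5,7-bis(benzyloxy)-3-[3,4-bis(benzyloxy)-5-bromophenyl]-4H-chromen-4-one)
Product: 8 prenylisoflavone (5,7-bis(benzyloxy)-3-[3,4-bis(benzyloxy)-5-(3-methylbut-2-en-1-yl)phenyl]-4H-chromen-4-one)
Conditions: prenyl–SnBu3 (1.5 equiv), Pd(PPh3)4 (5 mol %), DMF, 95 °C
Reagents that add atoms: tributyl(3-methylbut-2-en-1-yl)stannane, CCCC[Sn](CCCC)(CCCC)CC=C(C)C
Why: Stille coupling in which oxidative addition at the aryl bromide, transfer of the allylic stannane through its α-carbon and reductive elimination give the linear prenyl arene, while the chromone and benzyl ethers are untouched.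

**Step 6**
Reactants: 8 prenylisoflavone (5,7-bis(benzyloxy)-3-[3,4-bis(benzyloxy)-5-(3-methylbut-2-en-1-yl)phenyl]-4H-chromen-4-one)
Product: 9 epoxyisoflavone (5,7-bis(benzyloxy)-3-[3,4-bis(benzyloxy)-5-{[(2R)-3,3-dimethyloxiran-2-yl]methyl}phenyl]-4H-chromen-4-one)
Conditions: D-fructose-derived Shi ketone (30 mol %), Oxone, K2CO3, Bu4NHSO4, Na2B4O7–EDTA buffer, MeCN–DMM–H2O, 0 °C
Reagents that add atoms: potassium peroxymonosulfate (active part of Oxone), [K+].[O-]S(=O)(=O)OO
Why: Shi asymmetric epoxidation, in which the chiral dioxirane attacks the electron-rich trisubstituted prenyl alkene through a spiro transition state on the face that gives the (R)-oxirane, while the electron-poor chromone C2=C3 bond and the still-flat C3 are unaffected by the basic medium.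

**Step 7**
Reactants: 9 epoxyisoflavone (5,7-bis(benzyloxy)-3-[3,4-bis(benzyloxy)-5-{[(2R)-3,3-dimethyloxiran-2-yl]methyl}phenyl]-4H-chromen-4-one)
Product: 11 cis-carbinol ((3S,4S)-5,7-bis(benzyloxy)-3-[3,4-bis(benzyloxy)-5-{[(2R)-3,3-dimethyloxiran-2-yl]methyl}phenyl]chroman-4-ol), via C3-epimerising isoflavanone 10 (not isolated)
Conditions: RuCl[(S,S)-TsDPEN](p-cymene) (3 mol %), HCO2H–Et3N (1:1), EtOAc, 40 °C
Reagents that add atoms: none
Why: Noyori–Ikariya asymmetric transfer hydrogenation with dynamic kinetic resolution, in which Ru–H first adds hydride to C2, the resulting isoflavanone epimerises quickly at C3 in the amine-buffered medium, and the (S,S)-catalyst reduces only the (3S)-ketone on the face opposite the aryl group, so that C4 (S) and C3 (S, cis) are set together while the oxirane survives the non-acidic formate.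

**Step 8**
Reactants: 11 cis-carbinol ((3S,4S)-5,7-bis(benzyloxy)-3-[3,4-bis(benzyloxy)-5-{[(2R)-3,3-dimethyloxiran-2-yl]methyl}phenyl]chroman-4-ol)
Product: 12 epoxyisoflavanone ((3S)-5,7-bis(benzyloxy)-3-[3,4-bis(benzyloxy)-5-{[(2R)-3,3-dimethyloxiran-2-yl]methyl}phenyl]chroman-4-one)
Conditions: Dess–Martin periodinane (1.3 equiv), NaHCO3, CH2Cl2, 0 °C to rt
Reagents that add atoms: none
Why: Dess–Martin oxidation of the benzylic carbinol under buffered neutral conditions returns the C4 ketone without enolisation, so C3 stays S and the oxirane is untouched.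

**Step 9**
Reactants: 12 epoxyisoflavanone ((3S)-5,7-bis(benzyloxy)-3-[3,4-bis(benzyloxy)-5-{[(2R)-3,3-dimethyloxiran-2-yl]methyl}phenyl]chroman-4-one)
Product: 13 target ((3S)-3-(3,4-dihydroxy-5-{[(2R)-3,3-dimethyloxiran-2-yl]methyl}phenyl)-5,7-dihydroxychroman-4-one)
Conditions: H2 (1 atm), 10% Pd/C, EtOAc, rt
Reagents that add atoms: none
Why: Catalytic hydrogenolysis of the four benzyl ethers under neutral conditions, which in a short run leaves the non-benzylic trialkyl oxirane, the hydrogen-bonded aryl ketone and the C3 stereocentre unchanged.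

**Compound list**
1 | phloroacetophenone (1-(2,4,6-trihydroxyphenyl)ethan-1-one) | CC(=O)c1c(O)cc(O)cc1O | starting material
2 | dibenzyl ketone (1-[2,4-bis(benzyloxy)-6-hydroxyphenyl]ethan-1-one) | CC(=O)c1c(O)cc(OCc2ccccc2)cc1OCc1ccccc1 | intermediate
3 | bromocatechol aldehyde (3-bromo-4,5-dihydroxybenzaldehyde) | O=Cc1cc(O)c(O)c(Br)c1 | starting material
4 | dibenzyl bromoaldehyde (3,4-bis(benzyloxy)-5-bromobenzaldehyde) | O=Cc1cc(OCc2ccccc2)c(OCc2ccccc2)c(Br)c1 | intermediate
5 | chalcone ((E)-1-[2,4-bis(benzyloxy)-6-hydroxyphenyl]-3-[3,4-bis(benzyloxy)-5-bromophenyl]prop-2-en-1-one) | O=C(/C=C/c1cc(OCc2ccccc2)c(OCc2ccccc2)c(Br)c1)c1c(O)cc(OCc2ccccc2)cc1OCc1ccccc1 | intermediate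
6 | keto acetal (racemic 1-[2,4-bis(benzyloxy)-6-hydroxyphenyl]-2-[3,4-bis(benzyloxy)-5-bromophenyl]-3,3-dimethoxypropan-1-one; not isolated) | COC(OC)C(c1cc(OCc2ccccc2)c(OCc2ccccc2)c(Br)c1)C(=O)c1c(O)cc(OCc2ccccc2)cc1OCc1ccccc1 | intermediate
7 | bromoisoflavone (5,7-bis(benzyloxy)-3-[3,4-bis(benzyloxy)-5-bromophenyl]-4H-chromen-4-one) | O=c1c(-c2cc(OCc3ccccc3)c(OCc3ccccc3)c(Br)c2)coc2cc(OCc3ccccc3)cc(OCc3ccccc3)c12 | intermediate
8 | prenylisoflavone (5,7-bis(benzyloxy)-3-[3,4-bis(benzyloxy)-5-(3-methylbut-2-en-1-yl)phenyl]-4H-chromen-4-one) | CC(C)=CCc1cc(-c2coc3cc(OCc4ccccc4)cc(OCc4ccccc4)c3c2=O)cc(OCc2ccccc2)c1OCc1ccccc1 | intermediate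
9 | epoxyisoflavone (5,7-bis(benzyloxy)-3-[3,4-bis(benzyloxy)-5-{[(2R)-3,3-dimethyloxiran-2-yl]methyl}phenyl]-4H-chromen-4-one) | CC1(C)O[C@@H]1Cc1cc(-c2coc3cc(OCc4ccccc4)cc(OCc4ccccc4)c3c2=O)cc(OCc2ccccc2)c1OCc1ccccc1 | intermediate
10 | C3-epimerising isoflavanone (5,7-bis(benzyloxy)-3-[3,4-bis(benzyloxy)-5-{[(2R)-3,3-dimethyloxiran-2-yl]methyl}phenyl]chroman-4-one, both C3 epimers in equilibrium; not isolated) | CC1(C)O[C@@H]1Cc1cc(C2COc3cc(OCc4ccccc4)cc(OCc4ccccc4)c3C2=O)cc(OCc2ccccc2)c1OCc1ccccc1 | intermediate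
11 | cis-carbinol ((3S,4S)-5,7-bis(benzyloxy)-3-[3,4-bis(benzyloxy)-5-{[(2R)-3,3-dimethyloxiran-2-yl]methyl}phenyl]chroman-4-ol) | CC1(C)O[C@@H]1Cc1cc([C@H]2COc3cc(OCc4ccccc4)cc(OCc4ccccc4)c3[C@H]2O)cc(OCc2ccccc2)c1OCc1ccccc1 | intermediate
12 | epoxyisoflavanone ((3S)-5,7-bis(benzyloxy)-3-[3,4-bis(benzyloxy)-5-{[(2R)-3,3-dimethyloxiran-2-yl]methyl}phenyl]chroman-4-one) | CC1(C)O[C@@H]1Cc1cc([C@H]2COc3cc(OCc4ccccc4)cc(OCc4ccccc4)c3C2=O)cc(OCc2ccccc2)c1OCc1ccccc1 | intermediate
13 | target ((3S)-3-(3,4-dihydroxy-5-{[(2R)-3,3-dimethyloxiran-2-yl]methyl}phenyl)-5,7-dihydroxychroman-4-one) | CC1(C)O[C@@H]1Cc1cc([C@H]2COc3cc(O)cc(O)c3C2=O)cc(O)c1O | target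

**Totals**
Total step count: 9. Longest linear sequence: 8 (step 1 or step 2, then steps 3 to 9).

**Steps most likely to fail**

Step 5 (Stille coupling). The hindered, electron-rich bromide may add slowly to Pd(0), and transfer of the allyl unit through its γ-carbon would give the branched 1,1-dimethylallyl isomer. The fallback sets out from 7 and comes back at 8 by reversing the polarity of the coupling. Miyaura borylation of 7 (B2pin2, PdCl2(dppf), KOAc, dioxane, 90 °C) gives pinacol boronate isoflavone F1. Suzuki coupling of F1 with prenyl bromide (Pd(PPh3)4, K2CO3, THF–H2O, 60 °C) runs through a π-prenyl palladium species that is arylated at its unsubstituted terminus and delivers 8.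

Step 7 (transfer-hydrogenation cascade). The electron-rich 5-benzyloxy isoflavone may accept hydride at C2 slowly, reduction of the peri-hindered ketone may stall, and the oxirane has to survive warm formate. The fallback sets out from 8 and comes back at 11; it fixes C3 by catalytic enantioselective protonation before the oxirane exists. L-Selectride (THF, −78 °C) adds hydride to C2 of 8 and TMSCl traps the enolate as silyl enol ether F2. A BINOL-derived N-triflyl thiophosphoramide (5 mol %) with phenol in toluene protonates F2 to (S)-isoflavanone F3, the catalyst antipode being chosen by a test run. L-Selectride at −78 °C reduces F3 from the face opposite the aryl group to prenyl cis-carbinol F4, whose C3 can no longer epimerise. Shi epoxidation of F4 under the conditions of step 6 gives 11.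

Step 9 (hydrogenolysis). Palladium may open the oxirane, or the freed ortho phenol may close on it to a dihydrobenzofuran or chroman. The fallback sets out from 7 and comes back at 13, using silyl ethers that leave with fluoride. BCl3 (CH2Cl2, −78 to 0 °C) strips the benzyl groups of 7 to bromo tetrol F5, and TBSOTf with 2,6-lutidine gives tetrasilyl bromoisoflavone F6. The main sequence is then repeated on the silyl series: Stille coupling gives silyl prenylisoflavone F7; Shi epoxidation, run near pH 8 with stoichiometric ketone to spare the aryl silyl ethers, gives silyl epoxyisoflavone F8; transfer hydrogenation via C3-epimerising silyl isoflavanone F9 gives silyl cis-carbinol F10; Dess–Martin oxidation gives silyl epoxyisoflavanone F11. Et3N·3HF in THF at 0 °C then releases 13.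

**Further compounds**
F1 | step 5 | pinacol boronate isoflavone (5,7-bis(benzyloxy)-3-[3,4-bis(benzyloxy)-5-(4,4,5,5-tetramethyl-1,3,2-dioxaborolan-2-yl)phenyl]-4H-chromen-4-one) | CC1(C)OB(c2cc(-c3coc4cc(OCc5ccccc5)cc(OCc5ccccc5)c4c3=O)cc(OCc3ccccc3)c2OCc2ccccc2)OC1(C)C
F2 | step 7 | silyl enol ether ({5,7-bis(benzyloxy)-3-[3,4-bis(benzyloxy)-5-(3-methylbut-2-en-1-yl)phenyl]-2H-chromen-4-yl}oxy(trimethyl)silane) | CC(C)=CCc1cc(C2=C(O[Si](C)(C)C)c3c(OCc4ccccc4)cc(OCc4ccccc4)cc3OC2)cc(OCc2ccccc2)c1OCc1ccccc1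
F3 | step 7 | (S)-isoflavanone ((3S)-5,7-bis(benzyloxy)-3-[3,4-bis(benzyloxy)-5-(3-methylbut-2-en-1-yl)phenyl]chroman-4-one) | CC(C)=CCc1cc([C@H]2COc3cc(OCc4ccccc4)cc(OCc4ccccc4)c3C2=O)cc(OCc2ccccc2)c1OCc1ccccc1
F4 | step 7 | prenyl cis-carbinol ((3S,4S)-5,7-bis(benzyloxy)-3-[3,4-bis(benzyloxy)-5-(3-methylbut-2-en-1-yl)phenyl]chroman-4-ol) | CC(C)=CCc1cc([C@H]2COc3cc(OCc4ccccc4)cc(OCc4ccccc4)c3[C@H]2O)cc(OCc2ccccc2)c1OCc1ccccc1
F5 | step 9 | bromo tetrol (3-(3-bromo-4,5-dihydroxyphenyl)-5,7-dihydroxy-4H-chromen-4-one) | O=c1c(-c2cc(O)c(O)c(Br)c2)coc2cc(O)cc(O)c12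
F6 | step 9 | tetrasilyl bromoisoflavone (3-[3-bromo-4,5-bis(tert-butyldimethylsilyloxy)phenyl]-5,7-bis(tert-butyldimethylsilyloxy)-4H-chromen-4-one) | O=c1c(-c2cc(O[Si](C)(C)C(C)(C)C)c(O[Si](C)(C)C(C)(C)C)c(Br)c2)coc2cc(O[Si](C)(C)C(C)(C)C)cc(O[Si](C)(C)C(C)(C)C)c12
F7 | step 9 | silyl prenylisoflavone (5,7-bis(tert-butyldimethylsilyloxy)-3-[3,4-bis(tert-butyldimethylsilyloxy)-5-(3-methylbut-2-en-1-yl)phenyl]-4H-chromen-4-one) | CC(C)=CCc1cc(-c2coc3cc(O[Si](C)(C)C(C)(C)C)cc(O[Si](C)(C)C(C)(C)C)c3c2=O)cc(O[Si](C)(C)C(C)(C)C)c1O[Si](C)(C)C(C)(C)C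
F8 | step 9 | silyl epoxyisoflavone (5,7-bis(tert-butyldimethylsilyloxy)-3-[3,4-bis(tert-butyldimethylsilyloxy)-5-{[(2R)-3,3-dimethyloxiran-2-yl]methyl}phenyl]-4H-chromen-4-one) | CC1(C)O[C@@H]1Cc1cc(-c2coc3cc(O[Si](C)(C)C(C)(C)C)cc(O[Si](C)(C)C(C)(C)C)c3c2=O)cc(O[Si](C)(C)C(C)(C)C)c1O[Si](C)(C)C(C)(C)C
F9 | step 9 | C3-epimerising silyl isoflavanone (5,7-bis(tert-butyldimethylsilyloxy)-3-[3,4-bis(tert-butyldimethylsilyloxy)-5-{[(2R)-3,3-dimethyloxiran-2-yl]methyl}phenyl]chroman-4-one, both C3 epimers; not isolated) | CC1(C)O[C@@H]1Cc1cc(C2COc3cc(O[Si](C)(C)C(C)(C)C)cc(O[Si](C)(C)C(C)(C)C)c3C2=O)cc(O[Si](C)(C)C(C)(C)C)c1O[Si](C)(C)C(C)(C)C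
F10 | step 9 | silyl cis-carbinol ((3S,4S)-5,7-bis(tert-butyldimethylsilyloxy)-3-[3,4-bis(tert-butyldimethylsilyloxy)-5-{[(2R)-3,3-dimethyloxiran-2-yl]methyl}phenyl]chroman-4-ol) | CC1(C)O[C@@H]1Cc1cc([C@H]2COc3cc(O[Si](C)(C)C(C)(C)C)cc(O[Si](C)(C)C(C)(C)C)c3[C@H]2O)cc(O[Si](C)(C)C(C)(C)C)c1O[Si](C)(C)C(C)(C)C
F11 | step 9 | silyl epoxyisoflavanone ((3S)-5,7-bis(tert-butyldimethylsilyloxy)-3-[3,4-bis(tert-butyldimethylsilyloxy)-5-{[(2R)-3,3-dimethyloxiran-2-yl]methyl}phenyl]chroman-4-one) | CC1(C)O[C@@H]1Cc1cc([C@H]2COc3cc(O[Si](C)(C)C(C)(C)C)cc(O[Si](C)(C)C(C)(C)C)c3C2=O)cc(O[Si](C)(C)C(C)(C)C)c1O[Si](C)(C)C(C)(C)C
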